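Rings: A is the quinone, B the para-phenylene, C the phenol ring, D the meta-phenylene.
- Cuts, in order: the aryl ether bond from the ring A oxygen to ring D, which opens the 18-membered ring; both ArCH2–CH2Ar bonds, each traced to a Wittig olefin; the ring B–O–ring C ether, traced to fluoride displacement on 4-fluorobenzaldehyde.
- Enabling feature: the ring A oxygen that carries ring D sits on the carbon between an oxygenated ring carbon (the carbonyl next to the ring CH) and the carbon bearing the ethano bridge, so in the benzyl-protected arene it is the single free, crowded but nucleophilic phenol. On ring D the carbon para to the ether oxygen and ortho to the bridge carbon is a CH in the target, so a nitro group can sit there, activate a fluoride on the ether carbon and later be excised.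
- Forward order: the ring A aldehyde (5 steps), the ring B–C phosphonium salt (4 steps) and the ring D phosphonium salt (3 steps) are made separately. They are joined by a Wittig reaction, nitrile-to-aldehyde reduction and a second Wittig reaction, and one diimide reduction saturates both olefins. MOM removal, macrocyclisation (the only ring formed), nitro removal, debenzylation and air oxidation follow.
- Stereochemistry: the target has no stereocentre, and olefin geometry is irrelevant because both double bonds are saturated.

Key step: step 18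

Remark on the chemistry: stilbenes 19, 21 and 22 are assumed to be carried as mixtures of olefin isomers, all of which converge on the single saturated compound 23.

**Route**

Step 1
Reactants: 1 2-methoxyhydroquinone
Product: 2 1,4-bis(benzyloxy)-2-methoxybenzene
Conditions: BnBr, K2CO3, DMF, 60 °C, under argon
Reagents that add atoms: benzyl bromide BrCc1ccccc1
Why: Double Williamson etherification of both phenols should proceed cleanly, the inert atmosphere keeping the electron-rich hydroquinone from oxidising to the quinone before it is alkylated.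

Step 2
Reactants: 2 1,4-bis(benzyloxy)-2-methoxybenzene
Product: 4 2,5-bis(benzyloxy)-4-methoxybenzaldehyde, via iminium chloride 3 (not isolated)
Conditions: POCl3, DMF, 0 → 70 °C; then H2O, rt
Reagents that add atoms: N,N-dimethylformamide CN(C)C=O; water O
Why: Vilsmeier–Haack formylation should attack the ring carbon para to the methoxy group and ortho to a benzyloxy group, the most activated open site of a 1,2,4-trialkoxybenzene, and the iminium salt is hydrolysed on work-up.

Step 3
Reactants: 4 2,5-bis(benzyloxy)-4-methoxybenzaldehyde
Product: 6 2,5-bis(benzyloxy)-4-methoxyphenol, via aryl formate 5 (not isolated)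
Conditions: mCPBA, CH2Cl2, 0 °C → rt; then K2CO3 (cat.), MeOH, rt
Reagents that add atoms: 3-chloroperoxybenzoic acid OOC(=O)c1cccc(Cl)c1
Why: In this Baeyer–Villiger (Dakin-type) oxidation the electron-rich aryl group migrates in preference to hydrogen, and the resulting aryl formate is methanolysed to the phenol.

Step 4
Reactants: 6 2,5-bis(benzyloxy)-4-methoxyphenol
Product: 7 3,6-bis(benzyloxy)-2-hydroxy-5-methoxybenzaldehyde
Conditions: MgCl2, Et3N, (CH2O)n, MeCN, reflux; then 1 M HCl
Reagents that add atoms: paraformaldehyde (as formaldehyde) C=O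
Why: In the magnesium-mediated ortho-formylation (Casnati–Skattebøl) the magnesium phenoxide delivers formaldehyde only to the single free ortho carbon, and the benzylic alkoxide is oxidised to the aldehyde by hydride transfer to a second formaldehyde.

Step 5
Reactants: 7 3,6-bis(benzyloxy)-2-hydroxy-5-methoxybenzaldehyde
Product: 8 3,6-bis(benzyloxy)-5-methoxy-2-(methoxymethoxy)benzaldehyde
Conditions: NaH, MOMCl, DMF, 0 °C → rt
Reagents that add atoms: chloromethyl methyl ether COCCl
Why: Williamson-type O-alkylation of the sodium phenoxide gives the MOM acetal, which masks the future nucleophile against ylide bases and against the activated fluoroarene introduced later.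

Step 6
Reactants: 9 3,4-dihydroxybenzonitrile
Product: 10 4-(benzyloxy)-3-hydroxybenzonitrile
Conditions: BnBr (1 equiv), K2CO3 (1 equiv), DMF, rt
Reagents that add atoms: benzyl bromide BrCc1ccccc1
Why: Regioselective Williamson monoalkylation is expected because the hydroxyl para to the nitrile is the more acidic and is the one deprotonated by one equivalent of carbonate.

Step 7
Reactants: 10 4-(benzyloxy)-3-hydroxybenzonitrile; 11 4-fluorobenzaldehyde
Product: 12 4-(benzyloxy)-3-(4-formylphenoxy)benzonitrile
Conditions: K2CO3, DMF, 130 °C
Reagents that add atoms: none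
Why: Intermolecular nucleophilic aromatic substitution, the phenoxide displacing fluoride para to the formyl group, forms the ring B–O–ring C ether and leaves ring B as an aldehyde and ring C as a nitrile, so the two termini are differentiated.

Step 8
Reactants: 12 4-(benzyloxy)-3-(4-formylphenoxy)benzonitrile
Product: 13 4-(benzyloxy)-3-[4-(hydroxymethyl)phenoxy]benzonitrile
Conditions: NaBH4, MeOH/THF, 0 °C
Reagents that add atoms: none
Why: Borohydride reduction is chemoselective for the aldehyde and leaves the nitrile untouched.

Step 9
Reactants: 13 4-(benzyloxy)-3-[4-(hydroxymethyl)phenoxy]benzonitrile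
Product: 14 {4-[2-(benzyloxy)-5-cyanophenoxy]benzyl}triphenylphosphonium bromide
Conditions: PPh3·HBr, MeCN, reflux
Reagents that add atoms: triphenylphosphine hydrobromide [Br-].c1ccc(cc1)[PH+](c1ccccc1)c1ccccc1
Why: Direct phosphonium salt formation from an electron-rich benzylic alcohol should work because the para-aryloxy group stabilises the benzylic cation that triphenylphosphine captures (substitution of the protonated alcohol).

Step 10
Reactants: 15 5-fluoro-2-nitrobenzaldehyde
Product: 16 (5-fluoro-2-nitrophenyl)methanol
Conditions: NaBH4, MeOH, 0 °C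
Reagents that add atoms: none
Why: Borohydride reduction of the aldehyde is fast at 0 °C, where neither the nitro group nor the activated fluoride reacts.

Step 11
Reactants: 16 (5-fluoro-2-nitrophenyl)methanol
Product: 17 2-(bromomethyl)-4-fluoro-1-nitrobenzene
Conditions: PBr3, CH2Cl2, 0 °C → rt
Reagents that add atoms: phosphorus tribromide BrP(Br)Br
Why: Conversion of a primary benzylic alcohol into the bromide through its phosphite ester and bromide displacement is a standard substitution.

Step 12
Reactants: 17 2-(bromomethyl)-4-fluoro-1-nitrobenzene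
Product: 18 (5-fluoro-2-nitrobenzyl)triphenylphosphonium bromide
Conditions: PPh3, toluene, reflux
Reagents that add atoms: triphenylphosphine c1ccc(cc1)P(c1ccccc1)c1ccccc1
Why: Quaternisation of triphenylphosphine by a benzylic bromide is a simple bimolecular substitution, and the neutral phosphine does not touch the aryl fluoride.

Step 13
Reactants: 8 3,6-bis(benzyloxy)-5-methoxy-2-(methoxymethoxy)benzaldehyde; 14 {4-[2-(benzyloxy)-5-cyanophenoxy]benzyl}triphenylphosphonium bromide
Product: 19 4-(benzyloxy)-3-(4-{2-[3,6-bis(benzyloxy)-5-methoxy-2-(methoxymethoxy)phenyl]ethenyl}phenoxy)benzonitrile (E/Z mixture)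
Conditions: KOtBu, THF, 0 °C; then 8, 0 °C → rt
Reagents that add atoms: none
Why: Wittig olefination of the 2,6-dialkoxybenzaldehyde with the semi-stabilised benzylic ylide joins ring A to ring B, and the nitrile is inert to the ylide and to tert-butoxide at room temperature.

Step 14
Reactants: 19 stilbene nitrile (E/Z mixture)
Product: 21 4-(benzyloxy)-3-(4-{2-[3,6-bis(benzyloxy)-5-methoxy-2-(methoxymethoxy)phenyl]ethenyl}phenoxy)benzaldehyde (E/Z mixture), via aldimine 20 (not isolated)
Conditions: i-Bu2AlH, CH2Cl2, −78 → −40 °C; MeOH, then aq. KNaC4H4O6 (potassium sodium tartrate), rt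
Reagents that add atoms: water O
Why: Partial reduction of an aryl nitrile with i-Bu2AlH stops at the N-aluminated imine, which hydrolyses to the aldehyde on the near-neutral tartrate work-up that spares the MOM acetal.

Step 15
Reactants: 21 stilbene aldehyde (E/Z mixture); 18 (5-fluoro-2-nitrobenzyl)triphenylphosphonium bromide
Product: 22 1-(benzyloxy)-2-(4-{2-[3,6-bis(benzyloxy)-5-methoxy-2-(methoxymethoxy)phenyl]ethenyl}phenoxy)-4-[2-(5-fluoro-2-nitrophenyl)ethenyl]benzene (mixture of olefin isomers)
Conditions: K2CO3, 18-crown-6 (cat.), CH2Cl2, reflux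
Reagents that add atoms: none
Why: Wittig olefination with the nitro-stabilised benzylic ylide under solid–liquid phase-transfer conditions attaches ring D, and carbonate is too weak a nucleophile to displace the activated fluoride.

Step 16
Reactants: 22 distilbene (mixture of olefin isomers)
Product: 23 1-(benzyloxy)-2-(4-{2-[3,6-bis(benzyloxy)-5-methoxy-2-(methoxymethoxy)phenyl]ethyl}phenoxy)-4-[2-(5-fluoro-2-nitrophenyl)ethyl]benzene
Conditions: 2-nitrobenzenesulfonyl hydrazide (excess, in portions), Et3N, THF, rt
Reagents that add atoms: none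
Why: Diimide reduction transfers hydrogen concertedly to both C=C bonds and, unlike catalytic hydrogenation, leaves the nitro group, the aryl fluoride and the benzyl ethers intact.

Step 17
Reactants: 23 MOM-protected bis(bibenzyl)
Product: 24 3,6-bis(benzyloxy)-2-[2-(4-{2-(benzyloxy)-5-[2-(5-fluoro-2-nitrophenyl)ethyl]phenoxy}phenyl)ethyl]-4-methoxyphenol (seco phenol)
Conditions: HCl (cat.), MeOH/THF, 50 °C
Reagents that add atoms: none
Why: Acid-catalysed acetal cleavage removes the MOM group alone, since benzyl ethers, the nitro group and the aryl fluoride are stable to methanolic acid.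

Step 18
Reactants: 24 seco phenol
Product: 25 nitro macrocycle (18-membered; ring A–O–ring D ether closed, nitro group on ring D para to the new ether oxygen, three benzyl ethers)
Conditions: K2CO3, degassed DMF, 60 °C, slow addition of 24 to a final 0.002 M
Reagents that add atoms: none
Why: Carbonate deprotonates the only free hydroxyl, the flanked ring A phenol; the phenoxide adds to the fluorine-bearing carbon of ring D to give a Meisenheimer adduct whose negative charge is carried by the para nitro group, and loss of fluoride completes the addition–elimination. The closest known reaction type is the intramolecular substitution of nitro-activated aryl fluorides by phenoxides that is used to close macrocyclic diaryl ethers. The 18-membered ring closes by macrocyclising O-arylation at the ring A–O–ring D bond, the two ethano bridges giving the seco chain enough freedom to bring its termini together. No stereocentre is formed. The step needs chemoselectivity and ring closure in preference to oligomerisation: all other oxygens are ethers, the fluoride para to the nitro group is the only activated leaving group, and slow addition at high dilution holds the intermolecular pathway down. A hindered, electron-rich phenoxide of this kind would be sluggish in copper-mediated arylation, yet it should attack a para-nitro fluoroarene readily.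

Step 19
Reactants: 25 nitro macrocycle
Product: 26 amino macrocycle (amino group in place of the nitro group on ring D)
Conditions: Zn dust, AcOH/THF, rt → 40 °C
Reagents that add atoms: none
Why: Dissolving-metal reduction of an aryl nitro group to the aniline does not cleave benzyl or diaryl ethers.

Step 20
Reactants: 26 amino macrocycle
Product: 28 tribenzyl macrocycle (ring D now a plain meta-phenylene), via diazonium chloride 27 (not isolated)
Conditions: NaNO2, aq. HCl, THF, 0 °C; then 50% aq. H3PO2 (large excess), 0 °C → rt
Reagents that add atoms: none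
Why: Diazotisation followed by hydrodediazoniation with hypophosphorous acid replaces the amino group by hydrogen through a radical chain in which hydrogen-atom transfer from the concentrated reductant should outrun any cyclisation of the aryl radical.

Step 21
Reactants: 28 tribenzyl macrocycle
Product: 30 CNP0332646.0 (target quinone), via hydroquinone 29 (not isolated)
Conditions: H2 (1 atm), Pd/C, EtOAc/MeOH, rt; filter; then air, silica gel, EtOAc, rt
Reagents that add atoms: none
Why: Hydrogenolysis removes all three benzyl ethers, and the electron-rich methoxy aryloxy hydroquinone then autoxidises in air to the para-quinone while the isolated ring C phenol is not oxidised.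

**Compound list**

1 | 2-methoxyhydroquinone (2-methoxybenzene-1,4-diol) | COc1cc(O)ccc1O | starting material
2 | 1,4-bis(benzyloxy)-2-methoxybenzene | COc1cc(OCc2ccccc2)ccc1OCc1ccccc1 | intermediate
3 | N-[2,5-bis(benzyloxy)-4-methoxybenzylidene]-N-methylmethanaminium chloride (iminium chloride) | C[N+](C)=Cc1cc(OCc2ccccc2)c(OC)cc1OCc1ccccc1.[Cl-] | intermediate
4 | 2,5-bis(benzyloxy)-4-methoxybenzaldehyde | O=Cc1cc(OCc2ccccc2)c(OC)cc1OCc1ccccc1 | intermediate
5 | 2,5-bis(benzyloxy)-4-methoxyphenyl formate (aryl formate) | O=COc1cc(OCc2ccccc2)c(OC)cc1OCc1ccccc1 | intermediate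
6 | 2,5-bis(benzyloxy)-4-methoxyphenol | Oc1cc(OCc2ccccc2)c(OC)cc1OCc1ccccc1 | intermediate
7 | 3,6-bis(benzyloxy)-2-hydroxy-5-methoxybenzaldehyde | O=Cc1c(O)c(OCc2ccccc2)cc(OC)c1OCc1ccccc1 | intermediate
8 | 3,6-bis(benzyloxy)-5-methoxy-2-(methoxymethoxy)benzaldehyde | O=Cc1c(OCOC)c(OCc2ccccc2)cc(OC)c1OCc1ccccc1 | intermediate
9 | 3,4-dihydroxybenzonitrile | N#Cc1ccc(O)c(O)c1 | starting material
10 | 4-(benzyloxy)-3-hydroxybenzonitrile | N#Cc1ccc(OCc2ccccc2)c(O)c1 | intermediate
11 | 4-fluorobenzaldehyde | O=Cc1ccc(F)cc1 | starting material
12 | 4-(benzyloxy)-3-(4-formylphenoxy)benzonitrile | N#Cc1ccc(OCc2ccccc2)c(Oc2ccc(C=O)cc2)c1 | intermediate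
13 | 4-(benzyloxy)-3-[4-(hydroxymethyl)phenoxy]benzonitrile | N#Cc1ccc(OCc2ccccc2)c(Oc2ccc(CO)cc2)c1 | intermediate
14 | {4-[2-(benzyloxy)-5-cyanophenoxy]benzyl}triphenylphosphonium bromide | N#Cc1ccc(OCc2ccccc2)c(Oc2ccc(C[P+](c3ccccc3)(c3ccccc3)c3ccccc3)cc2)c1.[Br-] | intermediate
15 | 5-fluoro-2-nitrobenzaldehyde | O=Cc1cc(F)ccc1[N+](=O)[O-] | starting material
16 | (5-fluoro-2-nitrophenyl)methanol | OCc1cc(F)ccc1[N+](=O)[O-] | intermediate
17 | 2-(bromomethyl)-4-fluoro-1-nitrobenzene | BrCc1cc(F)ccc1[N+](=O)[O-] | intermediate
18 | (5-fluoro-2-nitrobenzyl)triphenylphosphonium bromide | [O-][N+](=O)c1ccc(F)cc1C[P+](c1ccccc1)(c1ccccc1)c1ccccc1.[Br-] | intermediate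
19 | 4-(benzyloxy)-3-(4-{2-[3,6-bis(benzyloxy)-5-methoxy-2-(methoxymethoxy)phenyl]ethenyl}phenoxy)benzonitrile, E/Z mixture (stilbene nitrile) | N#Cc1ccc(OCc2ccccc2)c(Oc2ccc(C=Cc3c(OCOC)c(OCc4ccccc4)cc(OC)c3OCc3ccccc3)cc2)c1 | intermediate
20 | aldimine of 21 (CH=NH in place of the nitrile of 19), E/Z mixture | N=Cc1ccc(OCc2ccccc2)c(Oc2ccc(C=Cc3c(OCOC)c(OCc4ccccc4)cc(OC)c3OCc3ccccc3)cc2)c1 | intermediate
21 | 4-(benzyloxy)-3-(4-{2-[3,6-bis(benzyloxy)-5-methoxy-2-(methoxymethoxy)phenyl]ethenyl}phenoxy)benzaldehyde, E/Z mixture (stilbene aldehyde) | O=Cc1ccc(OCc2ccccc2)c(Oc2ccc(C=Cc3c(OCOC)c(OCc4ccccc4)cc(OC)c3OCc3ccccc3)cc2)c1 | intermediate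
22 | 1-(benzyloxy)-2-(4-{2-[3,6-bis(benzyloxy)-5-methoxy-2-(methoxymethoxy)phenyl]ethenyl}phenoxy)-4-[2-(5-fluoro-2-nitrophenyl)ethenyl]benzene, mixture of olefin isomers (distilbene) | [O-][N+](=O)c1ccc(F)cc1C=Cc1ccc(OCc2ccccc2)c(Oc2ccc(C=Cc3c(OCOC)c(OCc4ccccc4)cc(OC)c3OCc3ccccc3)cc2)c1 | intermediate
23 | 1-(benzyloxy)-2-(4-{2-[3,6-bis(benzyloxy)-5-methoxy-2-(methoxymethoxy)phenyl]ethyl}phenoxy)-4-[2-(5-fluoro-2-nitrophenyl)ethyl]benzene (MOM-protected bis(bibenzyl)) | [O-][N+](=O)c1ccc(F)cc1CCc1ccc(OCc2ccccc2)c(Oc2ccc(CCc3c(OCOC)c(OCc4ccccc4)cc(OC)c3OCc3ccccc3)cc2)c1 | intermediate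
24 | 3,6-bis(benzyloxy)-2-[2-(4-{2-(benzyloxy)-5-[2-(5-fluoro-2-nitrophenyl)ethyl]phenoxy}phenyl)ethyl]-4-methoxyphenol (seco phenol) | COc1cc(OCc2ccccc2)c(O)c(CCc2ccc(cc2)Oc2cc(ccc2OCc2ccccc2)CCc2cc(F)ccc2[N+](=O)[O-])c1OCc1ccccc1 | intermediate
25 | nitro macrocycle: 18-membered ring closed by the ring A–O–ring D ether; nitro group on ring D para to that oxygen and ortho to the ring D bridge carbon; benzyl ethers on both hydroquinone oxygens of ring A and on the ring C oxygen; methoxy on ring A | COc1cc(OCc2ccccc2)c2c(CCc3ccc(cc3)Oc3cc(ccc3OCc3ccccc3)CCc3cc(ccc3[N+](=O)[O-])O2)c1OCc1ccccc1 | intermediate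
26 | amino macrocycle: as 25 with an amino group in place of the nitro group | COc1cc(OCc2ccccc2)c2c(CCc3ccc(cc3)Oc3cc(ccc3OCc3ccccc3)CCc3cc(ccc3N)O2)c1OCc1ccccc1 | intermediate
27 | diazonium chloride: as 25 with a diazonium group in place of the nitro group, chloride counter-ion | COc1cc(OCc2ccccc2)c2c(CCc3ccc(cc3)Oc3cc(ccc3OCc3ccccc3)CCc3cc(ccc3[N+]#N)O2)c1OCc1ccccc1.[Cl-] | intermediate
28 | tribenzyl macrocycle: as 25 with hydrogen in place of the nitro group (ring D a plain meta-phenylene) | COc1cc(OCc2ccccc2)c2c(CCc3ccc(cc3)Oc3cc(ccc3OCc3ccccc3)CCc3cccc(c3)O2)c1OCc1ccccc1 | intermediate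
29 | hydroquinone: macrocycle with free hydroxyls on both hydroquinone oxygens of ring A and on ring C | COc1cc(O)c2c(CCc3ccc(cc3)Oc3cc(ccc3O)CCc3cccc(c3)O2)c1O | intermediate
30 | CNP0332646.0: macrocyclic 2-methoxy-1,4-benzoquinone carrying the ring D aryloxy group and the ethano bridge on adjacent quinone carbons, with a free phenol on ring C | COC1=CC(=O)C2=C(CCc3ccc(cc3)Oc3cc(ccc3O)CCc3cccc(c3)O2)C1=O | target

**Step count and risks**

Total step count: 21. Longest linear sequence: 14 steps (steps 1–5, then 13–21).

Steps most likely to fail: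

1. Step 18 (macrocyclisation). Intermolecular substitution may outrun ring closure, because the flanked phenoxide attacks slowly and the chain must fold; deprotonation of the benzylic CH2 ortho to the nitro group may also consume material. The fallback closes the same ring A–O–ring D bond by copper catalysis on an unactivated bromide. It sets out from aldehyde 21. Wittig olefination with commercial (3-bromobenzyl)triphenylphosphonium bromide (K2CO3, 18-crown-6, CH2Cl2, reflux) should give the bromo distilbene F1. Diimide reduction as in step 16 should give the saturated bromide F2, and HCl in MeOH/THF the bromo seco phenol F3. Intramolecular Ullmann etherification (CuI, picolinic acid, K3PO4, DMSO, 90 °C, high dilution; a ligand system that tolerates di-ortho-substituted phenols) would then give tribenzyl macrocycle 28. The route is rejoined at 28, so steps 19 and 20 fall away.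

2. Step 20 (removal of the amino group). After loss of nitrogen the aryl radical or cation may be intercepted by ring C across the ethano bridge (Pschorr-type closure to a dihydrophenanthrene) or transannularly before hydrogen transfer, and the diazonium ion may couple with the electron-rich rings. The fallback avoids the diazonium salt and sets out from nitro macrocycle 25. Palladium-catalysed reductive denitration (Pd(acac)2, BrettPhos, K3PO4, 2-propanol, 1,4-dioxane, 130 °C) replaces the nitro group by hydrogen through oxidative addition into the C–NO2 bond, exchange of nitrite for isopropoxide, β-hydride elimination and C–H reductive elimination. It comes back at 28 and makes no new compound (F0); step 19 is then not needed.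

3. Step 4 (ortho-formylation). Hydroxymethylation at the carbon wedged between the hydroxyl and a benzyloxy group may be slow, and the benzylic alcohol stage may condense with a second phenol to diarylmethanes. The fallback installs the carbon through a halogen and sets out from phenol 6. Ortho-bromination (NBS, i-Pr2NH cat., CH2Cl2, 0 °C), directed by the free hydroxyl, should give 3,6-bis(benzyloxy)-2-bromo-4-methoxyphenol F4. NaH and MOMCl in DMF should give the MOM ether 1,4-bis(benzyloxy)-3-bromo-5-methoxy-2-(methoxymethoxy)benzene F5. Bromine–lithium exchange (n-BuLi, THF, −78 °C), which is faster than benzylic deprotonation, and a DMF quench would deliver aldehyde 8. The route is rejoined at 8, so step 5 is skipped.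

Further compounds
F1 | step 18 | 1-(benzyloxy)-2-(4-{2-[3,6-bis(benzyloxy)-5-methoxy-2-(methoxymethoxy)phenyl]ethenyl}phenoxy)-4-[2-(3-bromophenyl)ethenyl]benzene, mixture of olefin isomers (bromo distilbene) | Brc1cccc(C=Cc2ccc(OCc3ccccc3)c(Oc3ccc(C=Cc4c(OCOC)c(OCc5ccccc5)cc(OC)c4OCc4ccccc4)cc3)c2)c1
F2 | step 18 | 1-(benzyloxy)-2-(4-{2-[3,6-bis(benzyloxy)-5-methoxy-2-(methoxymethoxy)phenyl]ethyl}phenoxy)-4-[2-(3-bromophenyl)ethyl]benzene (saturated bromide) | Brc1cccc(CCc2ccc(OCc3ccccc3)c(Oc3ccc(CCc4c(OCOC)c(OCc5ccccc5)cc(OC)c4OCc4ccccc4)cc3)c2)c1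
F3 | step 18 | 3,6-bis(benzyloxy)-2-[2-(4-{2-(benzyloxy)-5-[2-(3-bromophenyl)ethyl]phenoxy}phenyl)ethyl]-4-methoxyphenol (bromo seco phenol) | Brc1cccc(CCc2ccc(OCc3ccccc3)c(Oc3ccc(CCc4c(O)c(OCc5ccccc5)cc(OC)c4OCc4ccccc4)cc3)c2)c1
F0 | step 20 | none | none
F4 | step 4 | 3,6-bis(benzyloxy)-2-bromo-4-methoxyphenol | Oc1c(Br)c(OCc2ccccc2)c(OC)cc1OCc1ccccc1
F5 | step 4 | 1,4-bis(benzyloxy)-3-bromo-5-methoxy-2-(methoxymethoxy)benzene | COCOc1c(Br)c(OCc2ccccc2)c(OC)cc1OCc1ccccc1
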